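The target is what you want from this flask, yet once made it can take a further electrophile and become side product B, so before the next run you must choose between the blue and the teal charge of nucleophile, knowing what the dose buys and what standing buys.

- blue: electrophile 0.010 M; nucleophile 9.50 mM (fed, over 2.5 h); time 12 h; the fed solution adds 0.10 times the starting volume
- teal: electrophile 0.010 M; nucleophile 14.0 mM (fed, over 2.5 h); time 12 h; the fed solution adds 0.10 times the starting volume

    electrophile + nucleophile → acid set free + target (k1 = 83 /M/min)
    target ⇌ isomer of the product (K2 = 2.4, k2 = 0.026 /min)
    electrophile + target → side product B (k3 = 1.1 /M/min)
    nucleophile + acid set free ⇌ protonated nucleophile, settled at all times (K4 = 7.1 × 10⁵ /M)
    electrophile + acid set free → side product A (k5 = 0.20 /M/min)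

- percentages count the electrophile that a species holds: one side product B counts as two
- every charge counts on the volume at the start, and the solution that is fed holds the whole dose
- run time (blue): 12 h

1. part of the electrophile that has reacted at the end, blue
2. part of the electrophile that has reacted at the end, teal
3. what raising the concentration of nucleophile from its lowest to its highest value here does to the part of the electrophile that has reacted (changes below 5 percentage points count as none) (it rises / it falls / no change)

I reckon it this way. The binding of acid by nucleophile has a balance constant times electrophile charge of 7100, far above one, and because of this each coupling uses one nucleophile and binds a second. The coupled part of the charge is therefore 47.5% in blue and 70.0% in teal. Target turns into isomer with a half-life of 0.444 h, far shorter than the loss to side product B, so I let the two stand at balance, which leaves target 14.0% of the charge in blue and 20.6% in teal.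

Now replace the target curve by that mean level, held for the whole 12 h. The uncoupled electrophile then decays in a pseudo-first-order way with a drain half-life, the half-life of electrophile against side product B at the mean target level on the volume after the feed: 8.27 h in blue, 5.61 h in teal. That level runs too high during the feed, when target is still building, and again later, since each side product B takes up a target; against this it leaves out coupling after the feed, so the errors pull opposite ways. I commit to 80.8% for blue and 93.2% for teal. That favours teal for the next run: its uncoupled part is smaller, its drain half-life is shorter, and the gain of 12 percentage points exceeds the margin.

The forecast says 86% for blue, 97% for teal and it rises, on the ground that “each acid released ties up a second nucleophile”. Its figures stand above mine.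

The flask gives 84.3% for blue and 96.5% for teal, so going from blue to teal the reacted part of the electrophile changes as follows: it rises, by 12 points. In blue, the half-life of electrophile towards side product B at 1.48 h is 9.9 h, shorter than the run, and it stands at that one moment against the carried 8.27 h, which was reckoned for the whole run, while towards side product A the half-life is 43 h at 12.0 h, longer than the run. Read the blue flask at 20 h instead: the carried half-life gives 90.2% reacted, and the simulation gives 92.0%.

The constants used here belong to no real substance; the rest is arithmetic.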